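Remark on the chemistry: the spiro carbon of the target is (R) (CIP order O > N2 > C3a > C8′); it is assumed to be configurationally stable under neutral conditions and mobile only through the C7′ phenoxide or under strong acid.

## Structural features

The target is a spiro N,O-ketal: one sp3 carbon is at once C3 of a 4-methoxyisoindolin-1-one (benzene ring A fused to γ-lactam ring B; C1 is the carbonyl, N2 carries the 2-hydroxyethyl chain, C3a and C7a are the fusion carbons) and the sp3 carbon of a 2H-naphtho[1,8-bc]furan (five-membered ring C bridging the peri positions of naphthalene rings D and E). Naphthalene positions are primed here: the ring C oxygen sits on C1′ and the methyl on C3′ (ring E), the free hydroxyl on C7′ and the spiro carbon on C8′ (ring D). The spiro carbon is the only stereocentre; it is bonded to N2, the ring C oxygen, C3a and C8′, has no neighbouring stereocentre to relay from, and is crowded by the C4 methoxy group on one side and the C7′ hydroxyl on the other. The fragile element is this N,O-ketal: the C7′ phenoxide can expel the C1′ oxide (retro-oxa-Michael) to an ortho-quinone methide and re-close, which racemises the centre under base, acid can ionise the same carbon to an N-acyliminium ion, the free primary alcohol is a competing internal nucleophile for it, and the peri-fused ring C is strained. The real difficulty is to create a tetrasubstituted, heteroatom-bearing carbon between two ortho-substituted arenes and to obtain it as one enantiomer although it has a built-in racemisation channel. The feature exploited is that C7′ and C8′ bear adjacent oxygen and carbon substituents (the hydroxyl oxygen and C3) that are the two atoms of one carbonyl group of a phthalimide, so a C7′–C8′ aryne of ring D can take up the C3=O group of 22 in one event, after which the C1′ oxygen is in place to close ring C on C3.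

## Logic of the disconnections

29 from 28. No skeletal bond is cut; the last operation is the separation of the two enantiomers of 28. It is placed last because the event that creates the spiro carbon has no element of asymmetry to lean on, and because this carbon is expected to be mobile whenever the C7′ oxygen is an oxide, so enantiopurity installed earlier would be at risk in every basic step. The gain is that every earlier compound may be racemic or achiral; the demand is a separation, and a handling of 29, under non-basic conditions.

28 from 27. The O–CH2 bond of the side-chain ether is cut. The primary hydroxyl must be masked while an aryne and fluoride are present, and the mask must come off without acid or base, both of which can open the N,O-ketal. The gain is a spectator that is inert through steps 10 and 11; the demand is a hydrogenolysis that leaves the benzylic C3–O and C3–N bonds alone.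

27 from 18 and 22. Three bonds are cut: C3–C8′, O–C7′ and C3–O(C1′). C7′ and C8′ carry exactly the oxygen and the carbon of the C3 carbonyl of 22, so both can be delivered across a C7′–C8′ triple bond released from 18, and the C1′ oxygen of 18 is already in place to close ring C. The gain is large: spiro centre, ring C and C7′ hydroxyl arise in one operation from an achiral naphthalene and a one-step imide. The demand is equally large: an imide oxygen has to attack an aryne, it has to be the oxygen next to the methoxy group, it has to choose C7′, and the C1′ oxygen has to stay masked until the aryne is spent.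

22 from 19 and 20. Both C–N bonds of the imide are cut, which leads to two purchasable compounds; the forward step needs only heat and removal of water.

18 from 16, and 16 from 12. The S–O bond of the triflate and the C–Si bond ortho to it are cut. Silicon is brought in by directed metalation next to a carbamate because this reaches the single free ortho position without electrophilic halogenation of a naphthalene that has two activated rings; the carbamate is then the latent triflate. The demand is an exchange of carbamate for triflate that spares silicon on carbon and on oxygen.

12 from 9 by way of 11 and 10. The cuts are the carbamate C–O bond and, in the protecting-group sense, the O–Si bond of 10 and the O–benzyl bond that 10 loses. Here the two peri oxygens are told apart: the oxygen that came with 1 becomes the leaving group of the aryne precursor, the oxygen created by the annulation receives the fluoride-labile group. The demand is that the silyl group does not move across the peri gap once the second hydroxyl is free.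

9 from 6 by way of 7. Ring E is taken back to its dihydro level and the ester carbon is put back on its C2. The reason is that 6 is the direct product of a two-bond annulation; the price is one decarboxylation and one dehydrogenation.

6 from 2 and 3. The C3–C4 and C1–C2 bonds of the new ring are cut (Michael addition, then Dieckmann closure). This builds ring E with its methyl group and its oxygen peri to the oxygen of 2 with no regiochemical ambiguity. The demand is lateral deprotonation of 2 without attack on its ester.

2 from 1. The O–benzyl bond is cut; the phenol has to be capped before strong base is used.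

## Other disconnections considered

Alternative 1: The cut is made at C3–N2 and N2–C1, so that the lactam nitrogen is the last atom to enter ring B. In the forward sense the primary carboxamide A1 (ring C and the C3 quaternary centre in place, ring A carrying a free carboxylic acid ortho to C3, C7′ oxygen benzylated) undergoes a Hofmann rearrangement with a hypervalent iodine oxidant. C3 migrates from the amide carbon to nitrogen with retention, and the ortho carboxyl group acylates that nitrogen with decarboxylation to give the N-unsubstituted lactam A2.
- In its favour: both elementary reactions are of known type. The stereocentre of A1 has a protected C7′ oxygen and therefore no racemisation channel, so it could be secured once (for instance by resolving the corresponding acid) and carried through with retention. On stereochemical security this plan is better than the chosen one, which leaves the only stereocentre to a final separation.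
- Against it: A1 is itself the hard part, since its C3 must be assembled from ring A, ring C and a carboxyl carbon before the key step. The migrating carbon is tertiary, doubly benzylic and α-oxygenated, so the rearranged C3–N intermediate is prone to ionise at C3. The electron-rich naphthalene must survive the oxidant, and A2 still has to be N-alkylated next to the spiro centre and debenzylated.
- Comparison: in structure the plans are opposites (A1 carries the complexity into the key step, 18 and 22 are simple); in mechanism Alternative 1 is the safer; in step economy the chosen plan is clearly shorter.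

Alternative 2: Ring B is cut at C7a–C1, C3a–C3 and N2–C1, which dissects it into an aryne of ring A (from silyl triflate A3), isocyanide A4 as the C1 synthon and cyclic imidate A5, in which ring C, C3 and N2 with its side chain are already present. In the forward sense fluoride releases the aryne from A3, A4 adds to it at C7a, the carbanion left at C3a adds to the imidate carbon of A5 and the nitrogen anion closes on the activated isocyanide carbon, giving spiro amidine A6.
- In its favour: three bonds and ring B form in one operation from three pieces. The regiochemistry follows the well-understood preference of 3-methoxyarynes for attack meta to the methoxy group, which is the sense required and is better founded than the peri effect and the choice between two carbonyls on which step 11 depends. Ring C is never formed under basic conditions.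
- Against it: an imidate C=N is a much weaker electrophile than the aldehydes, ketones and N-sulfonyl imines of known aryne–isocyanide three-component couplings, so the aryl anion is more likely to be protonated or to take up a second isocyanide. A5 needs a 1,7-dioxygenated 8-carboxynaphthalene, which is no easier to make than 18. The N-tert-butyl amidine of A6 must be hydrolysed to the lactam under acid that threatens the N,O-ketal, before debenzylation, desilylation and resolution.
- Comparison: A6 is racemic as well, so the plans are equal on stereocontrol. Mechanistically both rest on one untested aryne trapping. The chosen plan delivers the lactam oxidation level and the free C7′ hydroxyl directly and needs two operations after the key step instead of four.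

Alternative 3: Only C3–N2 is cut. The substrate is racemic A7, in which ring C is closed and C3 still carries hydrogen. A mild two-electron oxidation of its C7′ phenol erases the stereocentre by forming the ortho-quinone methide, and the pendant secondary amide nitrogen adds to C3 (5-exo-trig) inside the hydrogen-bonded ion pair of a chiral phosphoric acid, giving A8.
- In its favour: it is the only plan of the four that sets the stereocentre by catalysis, stereoconvergently from a racemate and directly on the skeleton of the target. Additions to ortho-quinone methides under chiral phosphoric acid control are a developed reaction class, and only one desilylation follows. If the selectivity were high it would be better than the chosen plan in both stereocontrol and endgame.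
- Against it: the electrophilic carbon is fully substituted and sits between two ortho-substituted arenes, the nucleophile is a weak amide nitrogen, and the product N,O-ketal can re-ionise under the same acid, so the enantiomeric excess would be exposed to erosion. The quinone methide has its exocyclic double bond inside strained ring C. A7 needs a C8′-functionalised 1,7-dioxygenated naphthalene and a ring A aryl metal, a longer and less convergent sequence than steps 1 to 10.
- Comparison: the bond set is the same as in the chosen plan but C–N is formed last; it trades an untested aryne step for a demanding asymmetric one; the step counts are expected to be comparable, Alternative 3 winning only if no resolution is needed.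

Key step: step 11

## Route

Step 1
Reactants: 1 ethyl 2-hydroxy-6-methylbenzoate
Product: 2 ethyl 2-(benzyloxy)-6-methylbenzoate
Conditions: BnBr, K2CO3, DMF, 60 °C
Reagents that add atoms: benzyl bromide, BrCc1ccccc1
Why: Williamson etherification of the hydrogen-bonded salicylate hydroxyl; the benzyl ether resists LiN(iPr)2, hot LiCl/DMSO and bromide and is later removed under neutral conditions.

Step 2
Reactants: 2 ethyl 2-(benzyloxy)-6-methylbenzoate; 3 methyl crotonate
Product: 6 methyl 8-(benzyloxy)-1-hydroxy-3-methyl-3,4-dihydronaphthalene-2-carboxylate (racemic; enol form of the β-keto ester), via lithiated toluate 4 (not isolated), via Michael adduct enolate 5 (not isolated)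
Conditions: LiN(iPr)2 (2.2 equiv), THF, −78 °C; 3, −78 °C to rt; aq. HCl
Reagents that add atoms: none
Why: Michael–Dieckmann (Staunton–Weinreb) annulation: lateral lithiation of the ortho-toluate gives 4, which adds to the β-carbon of 3, and enolate 5 acylates itself on the neighbouring aryl ester; the product rests as its stabilised enolate until the quench. The two new ring bonds fix the peri dioxygenation and the methyl position; the single stereocentre of 6 is racemic and is destroyed in step 4.

Step 3
Reactants: 6 methyl 8-(benzyloxy)-1-hydroxy-3-methyl-3,4-dihydronaphthalene-2-carboxylate
Product: 7 8-(benzyloxy)-3-methyl-3,4-dihydronaphthalen-1(2H)-one (racemic)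
Conditions: LiCl, H2O, DMSO, 150 °C
Reagents that add atoms: none
Why: Krapcho dealkoxycarbonylation: chloride dealkylates the methyl ester of the β-keto ester and the β-keto carboxylate decarboxylates; the near-neutral conditions leave the benzyl ether intact.

Step 4
Reactants: 7 8-(benzyloxy)-3-methyl-3,4-dihydronaphthalen-1(2H)-one
Product: 9 8-(benzyloxy)-3-methylnaphthalen-1-ol, via bromo ketone 8 (not isolated)
Conditions: PhNMe3Br3, THF, 0 °C to rt; then Li2CO3, LiBr, DMF, 120 °C
Reagents that add atoms: none
Why: α-Bromination of the aryl ketone through its enol gives 8; dehydrobromination gives the conjugated enone, which is the keto tautomer of a 1-naphthol and aromatises at once, so the stereocentres of 8 are of no consequence.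

Step 5
Reactants: 9 8-(benzyloxy)-3-methylnaphthalen-1-ol
Product: 10 {[8-(benzyloxy)-3-methylnaphthalen-1-yl]oxy}tri(propan-2-yl)silane
Conditions: iPr3SiOTf, 2,6-lutidine, CH2Cl2, 0 °C to rt
Reagents that add atoms: triisopropylsilyl trifluoromethanesulfonate, CC(C)[Si](OS(=O)(=O)C(F)(F)F)(C(C)C)C(C)C
Why: Silylation of the peri-hindered naphthol with a silyl triflate and a hindered pyridine base. Triisopropylsilyl is chosen over tert-butyldimethylsilyl because it is slower to migrate between the peri oxygens, survives n-BuLi, DBU and CsF, shields C8′ in the key step, and is still removed by Bu4NF within minutes.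

Step 6
Reactants: 10 {[8-(benzyloxy)-3-methylnaphthalen-1-yl]oxy}tri(propan-2-yl)silane
Product: 11 6-methyl-8-{[tri(propan-2-yl)silyl]oxy}naphthalen-1-ol
Conditions: H2 (1 atm), 10% Pd/C, EtOAc, rt
Reagents that add atoms: none
Why: Hydrogenolysis of the aryl benzyl ether is neutral, so the newly freed hydroxyl of 11 is not given a base that could move the silyl group across the peri gap; 11 is used at once in step 7.

Step 7
Reactants: 11 6-methyl-8-{[tri(propan-2-yl)silyl]oxy}naphthalen-1-ol
Product: 12 6-methyl-8-{[tri(propan-2-yl)silyl]oxy}naphthalen-1-yl N-(propan-2-yl)carbamate
Conditions: iPrNCO (excess), Et3N (cat.), CH2Cl2, 0 °C to rt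
Reagents that add atoms: isopropyl isocyanate, CC(C)N=C=O
Why: Base-catalysed addition of the naphthol to the isocyanate gives the N-monoalkyl O-aryl carbamate, the directing group for step 8. Excess isocyanate at low temperature is meant to trap the hydroxyl faster than the bulky silyl group can migrate; the regiochemical integrity of 12 is to be confirmed by HMBC and NOE.

Step 8
Reactants: 12 6-methyl-8-{[tri(propan-2-yl)silyl]oxy}naphthalen-1-yl N-(propan-2-yl)carbamate
Product: 16 6-methyl-8-{[tri(propan-2-yl)silyl]oxy}-2-(trimethylsilyl)naphthalen-1-yl N-(propan-2-yl)carbamate, via N-silyl carbamate 13 (not isolated), via aryllithium 14 (not isolated), via N-silyl C-silyl carbamate 15 (not isolated)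
Conditions: tBuMe2SiOTf, TMEDA, Et2O, 0 °C to rt; n-BuLi, TMEDA, −78 °C; Me3SiCl, −78 °C to rt; aq. NaHSO4
Reagents that add atoms: chlorotrimethylsilane, C[Si](C)(C)Cl
Why: Directed ortho-metalation: the carbamate N–H is silylated first (13), so n-BuLi·TMEDA deprotonates only the ring position ortho to the carbamate (the other ortho position is the ring fusion and the peri position carries oxygen) to give 14. Me3SiCl quenches 14 before any anionic ortho-Fries shift, and the N-silyl group of 15 is lost in the acidic work-up; no halogenation of the electron-rich naphthalene is needed.

Step 9
Reactants: 16 6-methyl-8-{[tri(propan-2-yl)silyl]oxy}-2-(trimethylsilyl)naphthalen-1-yl N-(propan-2-yl)carbamate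
Product: 18 6-methyl-8-{[tri(propan-2-yl)silyl]oxy}-2-(trimethylsilyl)naphthalen-1-yl trifluoromethanesulfonate, via naphthoxide 17 (not isolated)
Conditions: DBU, Et2NH, MeCN (anhydrous), 40 °C; then PhNTf2, rt
Reagents that add atoms: N-phenylbis(trifluoromethanesulfonimide), O=S(=O)(N(c1ccccc1)S(=O)(=O)C(F)(F)F)C(F)(F)F
Why: DBU triggers E1cB loss of isopropyl isocyanate from the carbamate (scavenged by Et2NH as a urea) and naphthoxide 17 is triflated in the same flask, the established carbamate-to-triflate exchange for ortho-silylaryl triflates. Anhydrous conditions keep the aryl silyl ether on, and a shift of the triisopropylsilyl group onto the oxide flanked by Me3Si is sterically disfavoured.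

Step 10
Reactants: 19 3-methoxyphthalic anhydride; 20 2-(benzyloxy)ethan-1-amine
Product: 22 2-[2-(benzyloxy)ethyl]-4-methoxyisoindoline-1,3-dione, via amic acid 21 (not isolated)
Conditions: toluene, Et3N (cat.), reflux, Dean–Stark
Reagents that add atoms: none
Why: Aminolysis of the anhydride gives amic acid 21 (either regioisomer), which cyclodehydrates to the imide on azeotropic removal of water; the benzyl ether is inert.

Step 11
Reactants: 18 6-methyl-8-{[tri(propan-2-yl)silyl]oxy}-2-(trimethylsilyl)naphthalen-1-yl trifluoromethanesulfonate; 22 2-[2-(benzyloxy)ethyl]-4-methoxyisoindoline-1,3-dione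
Product: 27 racemic O-benzyl ether of the target (2-[2-(benzyloxy)ethyl]-4-methoxyisoindolin-1-one spiro-linked through C3 to C7′-hydroxy-C3′-methyl-2H-naphtho[1,8-bc]furan), via naphthalyne 23 (not isolated), via spiro oxete 24 (not isolated), via quinone methide 25 (not isolated), via peri oxide 26 (not isolated)
Conditions: 22 (5 equiv), CsF, MeCN/toluene, rt, slow addition of 18; then Bu4NF, THF, 0 °C; AcOH
Reagents that add atoms: none
Why: Proposed new method: fluoride-induced 1,2-elimination of the ortho-silylaryl triflate gives naphthalyne 23; the carbonyl oxygen of 22 that is conjugated with the C4 methoxy group adds to C7′ while the carbanion developing at C8′ closes on the now activated carbonyl carbon C3 (a formal [2+2] addition to spiro oxete 24), and 4π electrocyclic opening of 24 gives the push–pull ortho-quinone methide 25, which carries ring B intact. The closest known reaction type is the formal [2+2] addition of arynes to the C=O group of formamides, which gives ortho-quinone methides that are trapped by nucleophiles (the insertion of arynes into the C–O bond of carboxylic acids to ortho-hydroxyaryl ketones is related); an imide carbonyl has not been used in this way. In the second stage Bu4NF removes the triisopropylsilyl group and the C1′ oxide of 26 adds to C3, closing five-membered ring C by a formally 5-endo-trig oxa-Michael addition (both C3 and C8′ lie in the new ring); the crowded methide is twisted towards an N-acyliminium naphtholate, so the oxide can reach C3 in the naphthalene plane, and rearomatisation of ring D drives the closure. The oxete is only transient and ring B is brought in by 22, so ring C is the one ring made. The spiro carbon is created without any chiral element and 27 forms as the racemate. Regiochemistry at the aryne is secured by the peri triisopropylsilyloxy group, which shields C8′ and adds to the normal preference of 1,2-naphthalynes for attack at the β-carbon; the choice of carbonyl rests only on the higher electron density of the oxygen conjugated with the methoxy group, so the regioisomeric spiro lactam is the by-product to expect. Chemoselectivity is protected by keeping the C1′ oxygen silylated until 18 is spent, so that no phenoxide (a far better aryne trap than an imide) is present in the first stage, by a large excess of 22 and by slow addition of 18.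

Step 12
Reactants: 27 racemic O-benzyl ether of the target
Product: 28 racemic target (2-(2-hydroxyethyl)-4-methoxyisoindolin-1-one spiro-linked through C3 to C7′-hydroxy-C3′-methyl-2H-naphtho[1,8-bc]furan)
Conditions: H2 (1 atm), 10% Pd/C, EtOAc, rt
Reagents that add atoms: none
Why: Catalytic hydrogenolysis of the primary alkyl benzyl ether under neutral conditions, which avoid both the phenoxide and the N-acyliminium ion; the spiro C3–O and C3–N bonds are benzylic but fully substituted and shielded by the flanking groups, so they should not reach the catalyst surface.

Step 13
Reactants: 28 racemic target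
Product: 29 (R)-target, CNP0434366.1
Conditions: preparative SFC, amylose tris(3,5-dimethylphenylcarbamate) chiral phase, CO2/MeOH, no amine additive
Reagents that add atoms: none
Why: Chromatographic resolution on a polysaccharide chiral stationary phase should separate the enantiomers of this rigid, hydrogen-bond-donating spiro compound; the eluent is kept free of base because the centre is expected to racemise through the C7′ phenoxide. The (S) enantiomer can be racemised with catalytic Et3N and resubmitted, and the (R) fraction is to be identified by comparing its electronic circular dichroism with the calculated curve.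

## Compound list

1 | ethyl 2-hydroxy-6-methylbenzoate | CCOC(=O)c1c(C)cccc1O | starting material
2 | ethyl 2-(benzyloxy)-6-methylbenzoate | CCOC(=O)c1c(C)cccc1OCc1ccccc1 | intermediate
3 | methyl (E)-but-2-enoate (methyl crotonate) | C/C=C/C(=O)OC | starting material
4 | ethyl 2-(benzyloxy)-6-(lithiomethyl)benzoate (lithiated toluate) | CCOC(=O)c1c(C[Li])cccc1OCc1ccccc1 | intermediate (not isolated)
5 | lithium enolate of methyl 4-[3-(benzyloxy)-2-(ethoxycarbonyl)phenyl]-3-methylbutanoate (racemic) | CCOC(=O)c1c(CC(C)C=C(OC)O[Li])cccc1OCc1ccccc1 | intermediate (not isolated)
6 | methyl 8-(benzyloxy)-1-hydroxy-3-methyl-3,4-dihydronaphthalene-2-carboxylate (racemic; enol form of the β-keto ester) | COC(=O)C1=C(O)c2c(OCc3ccccc3)cccc2CC1C | intermediate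
7 | 8-(benzyloxy)-3-methyl-3,4-dihydronaphthalen-1(2H)-one (racemic) | CC1CC(=O)c2c(OCc3ccccc3)cccc2C1 | intermediate
8 | 8-(benzyloxy)-2-bromo-3-methyl-3,4-dihydronaphthalen-1(2H)-one (racemic, mixture of diastereomers) | CC1Cc2cccc(OCc3ccccc3)c2C(=O)C1Br | intermediate (not isolated)
9 | 8-(benzyloxy)-3-methylnaphthalen-1-ol | Cc1cc(O)c2c(OCc3ccccc3)cccc2c1 | intermediate
10 | {[8-(benzyloxy)-3-methylnaphthalen-1-yl]oxy}tri(propan-2-yl)silane | Cc1cc(O[Si](C(C)C)(C(C)C)C(C)C)c2c(OCc3ccccc3)cccc2c1 | intermediate
11 | 6-methyl-8-{[tri(propan-2-yl)silyl]oxy}naphthalen-1-ol | Cc1cc(O[Si](C(C)C)(C(C)C)C(C)C)c2c(O)cccc2c1 | intermediate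
12 | 6-methyl-8-{[tri(propan-2-yl)silyl]oxy}naphthalen-1-yl N-(propan-2-yl)carbamate | Cc1cc(O[Si](C(C)C)(C(C)C)C(C)C)c2c(OC(=O)NC(C)C)cccc2c1 | intermediate
13 | 6-methyl-8-{[tri(propan-2-yl)silyl]oxy}naphthalen-1-yl N-[tert-butyl(dimethyl)silyl]-N-(propan-2-yl)carbamate | Cc1cc(O[Si](C(C)C)(C(C)C)C(C)C)c2c(OC(=O)N(C(C)C)[Si](C)(C)C(C)(C)C)cccc2c1 | intermediate (not isolated)
14 | 2-lithio derivative of 13 | Cc1cc(O[Si](C(C)C)(C(C)C)C(C)C)c2c(OC(=O)N(C(C)C)[Si](C)(C)C(C)(C)C)c([Li])ccc2c1 | intermediate (not isolated)
15 | 2-(trimethylsilyl) derivative of 13 | Cc1cc(O[Si](C(C)C)(C(C)C)C(C)C)c2c(OC(=O)N(C(C)C)[Si](C)(C)C(C)(C)C)c([Si](C)(C)C)ccc2c1 | intermediate (not isolated)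
16 | 6-methyl-8-{[tri(propan-2-yl)silyl]oxy}-2-(trimethylsilyl)naphthalen-1-yl N-(propan-2-yl)carbamate | Cc1cc(O[Si](C(C)C)(C(C)C)C(C)C)c2c(OC(=O)NC(C)C)c([Si](C)(C)C)ccc2c1 | intermediate
17 | 6-methyl-8-{[tri(propan-2-yl)silyl]oxy}-2-(trimethylsilyl)naphthalen-1-olate (DBU-H+ salt; anion drawn) | Cc1cc(O[Si](C(C)C)(C(C)C)C(C)C)c2c([O-])c([Si](C)(C)C)ccc2c1 | intermediate (not isolated)
18 | 6-methyl-8-{[tri(propan-2-yl)silyl]oxy}-2-(trimethylsilyl)naphthalen-1-yl trifluoromethanesulfonate (aryne precursor) | Cc1cc(O[Si](C(C)C)(C(C)C)C(C)C)c2c(OS(=O)(=O)C(F)(F)F)c([Si](C)(C)C)ccc2c1 | intermediate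
19 | 3-methoxyphthalic anhydride | COc1cccc2c1C(=O)OC2=O | starting material
20 | 2-(benzyloxy)ethan-1-amine | NCCOCc1ccccc1 | starting material
21 | 2-{[2-(benzyloxy)ethyl]carbamoyl}-6-methoxybenzoic acid (amic acid; one of two regioisomers, both give 22) | COc1cccc(C(=O)NCCOCc2ccccc2)c1C(=O)O | intermediate (not isolated)
22 | 2-[2-(benzyloxy)ethyl]-4-methoxyisoindoline-1,3-dione (N-(2-benzyloxyethyl)-3-methoxyphthalimide) | COc1cccc2c1C(=O)N(CCOCc1ccccc1)C2=O | intermediate
23 | 6-methyl-8-{[tri(propan-2-yl)silyl]oxy}-1,2-didehydronaphthalene (1,2-naphthalyne; triple bond between C7′ and C8′) | Cc1cc(O[Si](C(C)C)(C(C)C)C(C)C)c2C#CC=Cc2c1 | intermediate (not isolated)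
24 | spiro oxete: 2-[2-(benzyloxy)ethyl]-4-methoxyisoindolin-1-one whose C3 is bonded to C8′ and, through oxygen, to C7′ of the C1′-triisopropylsilyloxy-C3′-methylnaphthalene (racemic) | COc1cccc2c1C1(Oc3ccc4cc(C)cc(O[Si](C(C)C)(C(C)C)C(C)C)c4c31)N(CCOCc1ccccc1)C2=O | intermediate (not isolated)
25 | 2-[2-(benzyloxy)ethyl]-4-methoxy-3-[6-methyl-2-oxo-8-{[tri(propan-2-yl)silyl]oxy}naphthalen-1(2H)-ylidene]isoindolin-1-one (ortho-quinone methide; alkene geometry open) | COc1cccc2c1C(=C1C(=O)C=Cc3cc(C)cc(O[Si](C(C)C)(C(C)C)C(C)C)c31)N(CCOCc1ccccc1)C2=O | intermediate (not isolated)
26 | 8-oxido analogue of 25 (tetrabutylammonium salt) | COc1cccc2c1C(=C1C(=O)C=Cc3cc(C)cc([O-])c31)N(CCOCc1ccccc1)C2=O.CCCC[N+](CCCC)(CCCC)CCCC | intermediate (not isolated)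
27 | racemic O-benzyl ether of the target: 2-[2-(benzyloxy)ethyl]-4-methoxyisoindolin-1-one spiro-linked through C3 to C7′-hydroxy-C3′-methyl-2H-naphtho[1,8-bc]furan (racemate; (R) enantiomer drawn) | COc1cccc2c1[C@@]1(Oc3cc(C)cc4ccc(O)c1c34)N(CCOCc3ccccc3)C2=O | intermediate
28 | racemic target: 2-(2-hydroxyethyl)-4-methoxyisoindolin-1-one spiro-linked through C3 to C7′-hydroxy-C3′-methyl-2H-naphtho[1,8-bc]furan (racemate; (R) enantiomer drawn) | COc1cccc2c1[C@@]1(Oc3cc(C)cc4ccc(O)c1c34)N(CCO)C2=O | intermediate
29 | (R)-target, CNP0434366.1: (3R)-2-(2-hydroxyethyl)-4-methoxyisoindolin-1-one spiro-linked through C3 to C7′-hydroxy-C3′-methyl-2H-naphtho[1,8-bc]furan | COc1cccc2c1[C@@]1(Oc3cc(C)cc4ccc(O)c1c34)N(CCO)C2=O | target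

## Step count and least certain steps

Total: 13 steps. Longest linear sequence: 12 steps (steps 1 to 9 and 11 to 13, from 1); step 10 is a one-step branch that joins at step 11.

Step 11 (key step, proposed new method). What may go wrong:
- The aryne may be consumed faster by fluoride, by solvent, by itself or by oxygen nucleophiles formed during the reaction than by the weakly nucleophilic imide oxygen.
- The carbonyl remote from the methoxy group may react, or the oxygen may attack C8′ instead of C7′.
- The C8′ carbanion may be protonated before it closes on C3, leaving only O-arylation.
- The quinone methide may be diverted before the peri oxygen is released.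

Fallback by known chemistry, from 18 and 21 back to 27: step 10 is stopped at room temperature before dehydration and the regioisomer of 21 drawn in the list is crystallised. 21 is deprotonated with Cs2CO3 and heated with 18 and CsF in THF. This is the known insertion of an aryne into the C–O bond of a carboxylic acid: the carboxylate oxygen arylates at C7′ and the C8′ carbanion attacks the ester carbonyl just formed, giving an ortho-hydroxyaryl ketone. The 2-aroylbenzamide so obtained would rest as its ring tautomer, hydroxy lactam F1. Bu4NF removes the silyl group to give triol hydroxy lactam F2, and catalytic TsOH in toluene ionises the tertiary hemiaminal to the N-acyliminium ion, which the C1′ hydroxyl captures to close ring C and give 27. A carboxylate is a far better aryne trap than an imide oxygen, and the choice between two carbonyls disappears.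

Step 7. What may go wrong: base-promoted migration of the silyl group between the two peri oxygens while one of them is free, which would scramble the only difference between the rings (the position of the methyl group) and lead to a regioisomeric aryne precursor.

Fallback, from 9 back to 27: the migratory silyl ether is replaced by a carbon-linked, fluoride-labile ether. Mitsunobu etherification of 9 with 2-(trimethylsilyl)ethanol gives ether F3. Hydrogenolysis gives naphthol F4, carbamoylation gives carbamate F5, directed ortho-silylation gives silyl carbamate F6 and carbamate-to-triflate exchange gives silyl triflate F7, all as in steps 6 to 9 but with no group that can move across the peri gap. F7 is used in step 11 in place of 18, with the second stage run with Bu4NF at 50 °C, where the 2-(trimethylsilyl)ethyl ether fragments to the peri oxide; the route is rejoined at 27.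

Step 12. What may go wrong: over-reduction, that is hydrogenolysis of the doubly benzylic spiro C3–O bond or partial hydrogenation of the naphthol ring, competing with cleavage of the side-chain benzyl ether.

Fallback, from 19 and 18 back to 28: the benzyl ether is given up for a silyl ether. 19 is condensed with commercial 2-[(tert-butyldiphenylsilyl)oxy]ethan-1-amine as in step 10 to give imide F8. Step 11 with F8 in place of 22, its second stage kept short at 0 °C, gives spiro silyl ether F9. HF·pyridine in THF/pyridine then removes the silyl group and gives 28 without any reductive step.

Step 13. What may go wrong: loss of enantiopurity by racemisation through the phenoxide and the ring-opened quinone methide during chromatography or concentration, or insufficient separation on the chiral phase.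

Fallback, from 28 back to 29: crystallisation-induced asymmetric transformation. 28 is slurried with one equivalent of an enantiopure amine base (1-phenylethylamine is the first candidate; base, handedness and solvent are to be chosen by screening). The C7′ phenoxide should racemise in solution through the quinone methide while the less soluble diastereomeric salt, ammonium phenoxide F10, crystallises. Filtration and partition between EtOAc and cold aqueous citric acid would liberate 29.

## Further compounds

F1 | step 11 | 2-[2-(benzyloxy)ethyl]-3-hydroxy-3-[2-hydroxy-6-methyl-8-{[tri(propan-2-yl)silyl]oxy}naphthalen-1-yl]-4-methoxyisoindolin-1-one (racemic hydroxy lactam) | COc1cccc2c1C(O)(c1c(O)ccc3cc(C)cc(O[Si](C(C)C)(C(C)C)C(C)C)c13)N(CCOCc1ccccc1)C2=O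
F2 | step 11 | 2-[2-(benzyloxy)ethyl]-3-(2,8-dihydroxy-6-methylnaphthalen-1-yl)-3-hydroxy-4-methoxyisoindolin-1-one (racemic) | COc1cccc2c1C(O)(c1c(O)ccc3cc(C)cc(O)c13)N(CCOCc1ccccc1)C2=O
F3 | step 7 | (2-{[8-(benzyloxy)-3-methylnaphthalen-1-yl]oxy}ethyl)trimethylsilane | Cc1cc(OCC[Si](C)(C)C)c2c(OCc3ccccc3)cccc2c1
F4 | step 7 | 6-methyl-8-[2-(trimethylsilyl)ethoxy]naphthalen-1-ol | Cc1cc(OCC[Si](C)(C)C)c2c(O)cccc2c1
F5 | step 7 | 6-methyl-8-[2-(trimethylsilyl)ethoxy]naphthalen-1-yl N-(propan-2-yl)carbamate | Cc1cc(OCC[Si](C)(C)C)c2c(OC(=O)NC(C)C)cccc2c1
F6 | step 7 | 6-methyl-8-[2-(trimethylsilyl)ethoxy]-2-(trimethylsilyl)naphthalen-1-yl N-(propan-2-yl)carbamate | Cc1cc(OCC[Si](C)(C)C)c2c(OC(=O)NC(C)C)c([Si](C)(C)C)ccc2c1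
F7 | step 7 | 6-methyl-8-[2-(trimethylsilyl)ethoxy]-2-(trimethylsilyl)naphthalen-1-yl trifluoromethanesulfonate | Cc1cc(OCC[Si](C)(C)C)c2c(OS(=O)(=O)C(F)(F)F)c([Si](C)(C)C)ccc2c1
F8 | step 12 | 2-{2-[(tert-butyldiphenylsilyl)oxy]ethyl}-4-methoxyisoindoline-1,3-dione | COc1cccc2c1C(=O)N(CCO[Si](c1ccccc1)(c1ccccc1)C(C)(C)C)C2=O
F9 | step 12 | racemic O-(tert-butyldiphenylsilyl) ether of the target (racemate; (R) enantiomer drawn) | COc1cccc2c1[C@@]1(Oc3cc(C)cc4ccc(O)c1c34)N(CCO[Si](c3ccccc3)(c3ccccc3)C(C)(C)C)C2=O
F10 | step 13 | 1-phenylethylammonium salt of the C7′ phenoxide of 29 (cation drawn without its configuration; handedness of the amine to be fixed by screening) | COc1cccc2c1[C@@]1(Oc3cc(C)cc4ccc([O-])c1c34)N(CCO)C2=O.CC([NH3+])c1ccccc1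
A1 | alternative 1 | target-configured primary carboxamide: C7′-benzyloxy-C3′-methyl-2H-naphtho[1,8-bc]furan carrying on its sp3 carbon a carboxamide and a 2-carboxy-6-methoxyphenyl group | COc1cccc(C(=O)O)c1[C@@]1(Oc2cc(C)cc3ccc(OCc4ccccc4)c1c23)C(N)=O
A2 | alternative 1 | N-unsubstituted spiro lactam, C7′ benzyl ether (target-configured) | COc1cccc2c1[C@@]1(Oc3cc(C)cc4ccc(OCc5ccccc5)c1c34)NC2=O
A3 | alternative 2 | 3-methoxy-2-(trimethylsilyl)phenyl trifluoromethanesulfonate | COc1cccc(OS(=O)(=O)C(F)(F)F)c1[Si](C)(C)C
A4 | alternative 2 | tert-butyl isocyanide | CC(C)(C)[N+]#[C-]
A5 | alternative 2 | cyclic imidate: C7′-benzyloxy-C3′-methyl-2H-naphtho[1,8-bc]furan-2-imine, N-[2-(tert-butyldimethylsilyloxy)ethyl] | Cc1cc2c3c(c1)ccc(OCc1ccccc1)c3C(=NCCO[Si](C)(C)C(C)(C)C)O2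
A6 | alternative 2 | spiro N-tert-butyl amidine of the protected target (racemate; target-configured enantiomer drawn) | COc1cccc2c1[C@@]1(Oc3cc(C)cc4ccc(OCc5ccccc5)c1c34)N(CCO[Si](C)(C)C(C)(C)C)C2=NC(C)(C)C
A7 | alternative 3 | racemic N-[2-(tert-butyldimethylsilyloxy)ethyl]-2-(C7′-hydroxy-C3′-methyl-2H-naphtho[1,8-bc]furan-2-yl)-3-methoxybenzamide | COc1cccc(C(=O)NCCO[Si](C)(C)C(C)(C)C)c1C1Oc2cc(C)cc3ccc(O)c1c23
A8 | alternative 3 | O-(tert-butyldimethylsilyl) ether of the target, (R) | COc1cccc2c1[C@@]1(Oc3cc(C)cc4ccc(O)c1c34)N(CCO[Si](C)(C)C(C)(C)C)C2=O
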